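## Retrosynthetic overview

1. Last bond: C8–propyl of the cyclobutane unit, by Negishi coupling on an (E)-iodomethylidene lactone; retention fixes the E-butylidene.
2. Key operation: a rhodium-catalysed enantioselective crossed [2+2] of (Z)-ligustilide (C6'=C7') with an ethynyl dienoyl pyrazole (C3a=C7a) builds the cyclobutane with all four stereocentres; iodolactonization in the same flask closes lactone B.
3. Both partners come from one dienyl triflate by Sonogashira coupling (pent-1-yne or ethynyltrimethylsilane); the triflate is made in two steps from methyl 2-oxocyclohexane-1-carboxylate.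
4. Ring order: six-membered carbocycles (bought) → lactone A (silver-catalysed 5-exo-dig, Z) → cyclobutane, then lactone B (same operation, E).

Numbering: ligustilide numbering throughout. Unit B (unprimed) is the unit whose C3a and C7a become cyclobutane carbons; unit A (primed) keeps C3a'=C7a' and bonds through C6' and C7'. "3a.7',7a.6'" means bonds C3a–C7' and C7a–C6'.

Target as read from the SMILES: 3'Z in unit A, 3E in unit B (propyl trans to the lactone oxygen), cyclobutane 3aS,7aR,6'S,7'R. Both ring fusions are cis, the two carbocycles lie on one face of the cyclobutane, and H-6', H-7' and lactone B lie on the other.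

Which enantiomer of the rhodium catalyst gives the drawn product is to be established on the first run.

## Route

Step 1
Reactants: 1 methyl 2-oxocyclohexane-1-carboxylate
Product: 4 methyl 6-oxocyclohex-1-ene-1-carboxylate, via α-phenylselanyl keto ester 2 (not isolated), via selenoxide 3 (not isolated)
Conditions: PhSeCl, pyridine, CH2Cl2, 0 °C; then 30% H2O2 (3 equiv), 0 °C to rt; crude 4 used at once
Reagents that add atoms: none
Why: Reich-type α-selenenylation of the β-keto ester and selenoxide syn-elimination work here because the selenium-bearing carbon has β-hydrogens only on the ring CH2, so the new C=C can form only in conjugation with both carbonyls; no stereocentre remains.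

Step 2
Reactants: 4 methyl 6-oxocyclohex-1-ene-1-carboxylate
Product: 5 methyl 2-{[(trifluoromethyl)sulfonyl]oxy}cyclohexa-1,5-diene-1-carboxylate
Conditions: Tf2O, i-Pr2NEt, CH2Cl2, −78 °C to −20 °C
Reagents that add atoms: trifluoromethanesulfonic anhydride, O=S(=O)(OS(=O)(=O)C(F)(F)F)C(F)(F)F
Why: Soft enolization and O-triflation, in which the γ-hydrogens of 4 belong to a vinylogous β-keto ester, so the amine gives the ester-stabilised cross-conjugated dienolate rather than the α'-enolate and Tf2O traps it on oxygen as the 1,5-dienyl triflate; no stereocentre.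

Step 3
Reactants: 5 methyl 2-{[(trifluoromethyl)sulfonyl]oxy}cyclohexa-1,5-diene-1-carboxylate; 6 pent-1-yne
Product: 7 methyl 2-(pent-1-yn-1-yl)cyclohexa-1,5-diene-1-carboxylate
Conditions: PdCl2(PPh3)2 (3 mol%), CuI (5 mol%), Et3N, THF, rt
Reagents that add atoms: none
Why: Sonogashira coupling of an electron-poor enol triflate with a terminal alkyne runs at room temperature and leaves the 1,3-diene untouched; no stereocentre.

Step 4
Reactants: 7 methyl 2-(pent-1-yn-1-yl)cyclohexa-1,5-diene-1-carboxylate
Product: 10 (Z)-ligustilide, via lithium carboxylate 8 (not isolated), via enynoic acid 9 (not isolated)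
Conditions: LiOH, THF/H2O, 0 °C to rt; then AcOH (to pH 5), AgNO3 (10 mol%), rt, dark
Reagents that add atoms: lithium hydroxide, [Li+].[OH-]
Why: Saponification followed by silver-catalysed cycloisomerization of the (Z)-2-en-4-ynoic acid, in which anti addition of the carboxylate oxygen and a proton across the alkyne is 5-exo-dig selective with silver salts and puts oxygen and propyl cis, which is the Z-butylidene.

Step 5
Reactants: 5 methyl 2-{[(trifluoromethyl)sulfonyl]oxy}cyclohexa-1,5-diene-1-carboxylate; 11 ethynyltrimethylsilane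
Product: 12 methyl 2-[(trimethylsilyl)ethynyl]cyclohexa-1,5-diene-1-carboxylate
Conditions: PdCl2(PPh3)2 (3 mol%), CuI (5 mol%), Et3N, THF, rt
Reagents that add atoms: none
Why: Same Sonogashira coupling as in step 3, the silyl cap preventing homocoupling and double coupling of the acetylene; no stereocentre.

Step 6
Reactants: 12 methyl 2-[(trimethylsilyl)ethynyl]cyclohexa-1,5-diene-1-carboxylate
Product: 14 2-ethynylcyclohexa-1,5-diene-1-carboxylic acid, via lithium carboxylate 13 (not isolated)
Conditions: LiOH, THF/H2O, 0 °C to rt; then 1 M HCl (to pH 3), 0 °C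
Reagents that add atoms: lithium hydroxide, [Li+].[OH-]
Why: Hydroxide saponifies the ester and in the same flask cleaves the C(sp)–Si bond (protodesilylation of an alkynylsilane), so acidification delivers the free ethynyl acid; no stereocentre.

Step 7
Reactants: 14 2-ethynylcyclohexa-1,5-diene-1-carboxylic acid; 15 3,5-dimethyl-1H-pyrazole
Product: 16 (3,5-dimethyl-1H-pyrazol-1-yl)(2-ethynylcyclohexa-1,5-dien-1-yl)methanone
Conditions: DCC, DMAP (10 mol%), CH2Cl2, 0 °C to rt
Reagents that add atoms: none
Why: Steglich-type carbodiimide coupling turns the acid into an N-acylpyrazole, the N,O-bidentate handle that the rhodium Lewis acid needs and that later serves as the leaving group; no stereocentre.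

Step 8
Reactants: 16 (3,5-dimethyl-1H-pyrazol-1-yl)(2-ethynylcyclohexa-1,5-dien-1-yl)methanone; 10 (Z)-ligustilide (3 equiv)
Product: 18 (3E,3aS,7aR,3'Z,6'S,7'R)-3-(iodomethylidene)-3-debutylidene-3a.7',7a.6'-diligustilide, via acylpyrazole cycloadduct 17 (not isolated)
Conditions: [Rh(C17H16NS)2(MeCN)2]PF6 (4 mol%; the enantiomer that gives 17; C17H16NS = cyclometalated 5-tert-butyl-2-phenylbenzothiazole), CH2Cl2, blue LEDs (450 nm), rt, N2; then MeCN/H2O (20:1), NIS (1.2 equiv), 0 °C to rt, dark
Reagents that add atoms: N-iodosuccinimide, O=C1CCC(=O)N1I; water, O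
Why: Proposed new method: the N,O-chelate of 16 on the chiral-at-metal trivalent rhodium Lewis acid is the only blue-light absorber, its triplet enoyl unit bonds C7a to the unsubstituted diene terminus C6' of 10 and then C3a to C7' (propargylic and pentadienyl radical centres, the usual orientation in which the alkene terminus goes to Cα), the tert-butylbenzothiazole wall of the complex blocks one face of C3a=C7a and so fixes C3a and C7a, the ring of 10 stacks over the tied-back carbocycle of 16 rather than over the metal-bound acyl group and so fixes C6' and C7' with both ring fusions cis, the closest known reaction being the enantioselective visible-light [2+2] photocycloaddition of α,β-unsaturated N-acylpyrazoles and 2-acylimidazoles with alkenes and dienes on this catalyst type; NIS then activates the cis ethynyl group, the acyl oxygen attacks anti in a 5-exo-dig iodolactonization (iodine trans to oxygen, hence E) and water releases the pyrazole, the closest known reaction being halolactonization of unsaturated tertiary amides and N-acyloxazolidinones with loss of the amine part.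

Step 9
Reactants: 18 (3E,3aS,7aR,3'Z,6'S,7'R)-3-(iodomethylidene)-3-debutylidene-3a.7',7a.6'-diligustilide; 19 propylzinc bromide
Product: 20 (3E,3aS,7aR,3'Z,6'S,7'R)-3a.7',7a.6'-diligustilide (CNP0371639.1)
Conditions: Pd(P(t-Bu)3)2 (5 mol%), THF/NMP, 0 °C to rt
Reagents that add atoms: none
Why: Negishi sp2–sp3 cross-coupling replaces iodine by propyl with retention of the alkene geometry, so propyl ends cis to C3a and trans to the lactone oxygen (E), the organozinc is mild enough for both enol lactones and the bulky phosphine lets reductive elimination outrun β-hydride elimination; the four stereocentres are untouched.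

## Compound list

1 | methyl 2-oxocyclohexane-1-carboxylate | COC(=O)C1CCCCC1=O | starting material
2 | methyl 2-oxo-1-(phenylselanyl)cyclohexane-1-carboxylate (racemic) | COC(=O)C1([Se]c2ccccc2)CCCCC1=O | intermediate
3 | methyl 2-oxo-1-(phenylseleninyl)cyclohexane-1-carboxylate (selenoxide, diastereomer mixture) | COC(=O)C1([Se](=O)c2ccccc2)CCCCC1=O | intermediate
4 | methyl 6-oxocyclohex-1-ene-1-carboxylate | COC(=O)C1=CCCCC1=O | intermediate
5 | methyl 2-{[(trifluoromethyl)sulfonyl]oxy}cyclohexa-1,5-diene-1-carboxylate | COC(=O)C1=C(OS(=O)(=O)C(F)(F)F)CCC=C1 | intermediate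
6 | pent-1-yne | CCCC#C | starting material
7 | methyl 2-(pent-1-yn-1-yl)cyclohexa-1,5-diene-1-carboxylate | CCCC#CC1=C(C(=O)OC)C=CCC1 | intermediate
8 | lithium 2-(pent-1-yn-1-yl)cyclohexa-1,5-diene-1-carboxylate | [Li+].CCCC#CC1=C(C(=O)[O-])C=CCC1 | intermediate
9 | 2-(pent-1-yn-1-yl)cyclohexa-1,5-diene-1-carboxylic acid | CCCC#CC1=C(C(=O)O)C=CCC1 | intermediate
10 | (Z)-ligustilide, (3Z)-3-butylidene-4,5-dihydro-2-benzofuran-1(3H)-one | CCC/C=C1\OC(=O)C2=C1CCC=C2 | intermediate
11 | ethynyltrimethylsilane | C#C[Si](C)(C)C | starting material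
12 | methyl 2-[(trimethylsilyl)ethynyl]cyclohexa-1,5-diene-1-carboxylate | COC(=O)C1=C(C#C[Si](C)(C)C)CCC=C1 | intermediate
13 | lithium 2-ethynylcyclohexa-1,5-diene-1-carboxylate | [Li+].[O-]C(=O)C1=C(C#C)CCC=C1 | intermediate
14 | 2-ethynylcyclohexa-1,5-diene-1-carboxylic acid | OC(=O)C1=C(C#C)CCC=C1 | intermediate
15 | 3,5-dimethyl-1H-pyrazole | Cc1cc(C)[nH]n1 | starting material
16 | (3,5-dimethyl-1H-pyrazol-1-yl)(2-ethynylcyclohexa-1,5-dien-1-yl)methanone | C#CC1=C(C(=O)n2nc(C)cc2C)C=CCC1 | intermediate
17 | (3aR,7aR,3'Z,6'S,7'R)-[2+2] cycloadduct of 16 (across C3a=C7a) and 10 (across C6'=C7'): cyclobutane C3a–C7a–C6'–C7', ethynyl on C3a, (3,5-dimethylpyrazol-1-yl)carbonyl on C7a, both cis to H-6' and H-7' | CCC/C=C1\OC(=O)C2=C1CC[C@H]1[C@@H]2[C@@]2(C#C)CCC=C[C@@]12C(=O)n1nc(C)cc1C | intermediate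
18 | (3E,3aS,7aR,3'Z,6'S,7'R)-3-(iodomethylidene)-3-debutylidene-3a.7',7a.6'-diligustilide (iodine in place of the propyl group on C8) | CCC/C=C1\OC(=O)C2=C1CC[C@H]1[C@@H]2[C@@]23CCC=C[C@@]12C(=O)O/C3=C/I | intermediate
19 | propylzinc bromide | CCC[Zn]Br | starting material
20 | (3E,3aS,7aR,3'Z,6'S,7'R)-3a.7',7a.6'-diligustilide (CNP0371639.1) | CCC/C=C1\OC(=O)C2=C1CC[C@H]1[C@@H]2[C@@]23CCC=C[C@@]12C(=O)O/C3=C/CCC | target

## Step count and risks

Total step count: 9. Longest linear sequence: 7 (steps 1, 2, 5, 6, 7, 8, 9).

**Most likely to fail, first: step 8.** The risks are: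
- a head-to-head adduct (C3a–C6', C7a–C7') instead of the wanted one;
- bonding through C6 of 16, which gives [4+2]-type adducts;
- energy transfer to 10 with racemic background dimers;
- attack of the pyrazole nitrogen instead of the acyl oxygen in the iodocyclization.

The fallback replaces catalyst control by auxiliary control; it sets out from 14 and comes back at 18. DCC/DMAP coupling of 14 with 4-benzyl-1,3-oxazolidin-2-one of the enantiomeric series that leads to 18 gives the imide 4-benzyl-3-[(2-ethynylcyclohexa-1,5-dien-1-yl)carbonyl]-1,3-oxazolidin-2-one F1. Its MgBr2·OEt2 chelate is irradiated with 10 (420 nm, thioxanthen-9-one as triplet sensitizer, CH2Cl2, −40 °C), the benzyl group shielding one face of C3a=C7a. This gives the imide cycloadduct F2, which is purified as one diastereomer; the auxiliary enantiomer is chosen by trial. NIS in wet MeCN then closes lactone B with release of the auxiliary and the route is rejoined at 18.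

**Second: step 9.** The iodide sits next to a quaternary carbon, so hydrodeiodination through β-hydride elimination and E/Z scrambling are the risks. The fallback brings in the three carbons as an allyl group and reduces afterwards; it sets out from 18 and comes back at 20. Stille coupling of 18 with allyltributylstannane (Pd(PPh3)4, CuI, DMF, rt) gives the (3E)-but-3-en-1-ylidene dimer F3. RhCl(PPh3)3 with H2 (1 atm, benzene, rt) then saturates only the monosubstituted terminal alkene and gives 20.

**Third: step 2.** Enone 4 dimerises readily and could be triflated as the α'-enolate. The fallback avoids the triflate and builds the diene by elimination; it sets out from 4 and comes back at 7 and at 12. Pent-1-yne 6 (n-BuLi, CeCl3, THF, −78 °C) adds 1,2 to the ketone of 4 and gives methyl 6-hydroxy-6-(pent-1-yn-1-yl)cyclohex-1-ene-1-carboxylate F4. Ac2O/DMAP/Et3N gives its acetate methyl 6-acetoxy-6-(pent-1-yn-1-yl)cyclohex-1-ene-1-carboxylate F5. DBU in CH2Cl2 then effects a vinylogous E1cB elimination (γ-deprotonation, loss of acetate) to 7. The same three operations with 11 in place of 6 give methyl 6-hydroxy-6-[(trimethylsilyl)ethynyl]cyclohex-1-ene-1-carboxylate F6, then methyl 6-acetoxy-6-[(trimethylsilyl)ethynyl]cyclohex-1-ene-1-carboxylate F7, then 12.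

Further compounds

F1 | step 8 | 4-benzyl-3-[(2-ethynylcyclohexa-1,5-dien-1-yl)carbonyl]-1,3-oxazolidin-2-one (one enantiomer; the SMILES of F1 and F2 omit the configuration of the auxiliary) | C#CC1=C(C(=O)N2C(=O)OCC2Cc2ccccc2)C=CCC1
F2 | step 8 | (3aR,7aR,3'Z,6'S,7'R)-imide cycloadduct: compound 17 with the 4-benzyl-2-oxo-1,3-oxazolidin-3-yl group in place of the pyrazolyl group | CCC/C=C1\OC(=O)C2=C1CC[C@H]1[C@@H]2[C@@]2(C#C)CCC=C[C@@]12C(=O)N1C(=O)OCC1Cc1ccccc1
F3 | step 9 | (3E,3aS,7aR,3'Z,6'S,7'R)-3-(but-3-en-1-ylidene)-3-debutylidene-3a.7',7a.6'-diligustilide | CCC/C=C1\OC(=O)C2=C1CC[C@H]1[C@@H]2[C@@]23CCC=C[C@@]12C(=O)O/C3=C/CC=C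
F4 | step 2 | methyl 6-hydroxy-6-(pent-1-yn-1-yl)cyclohex-1-ene-1-carboxylate (racemic) | CCCC#CC1(O)CCCC=C1C(=O)OC
F5 | step 2 | methyl 6-acetoxy-6-(pent-1-yn-1-yl)cyclohex-1-ene-1-carboxylate (racemic) | CCCC#CC1(OC(C)=O)CCCC=C1C(=O)OC
F6 | step 2 | methyl 6-hydroxy-6-[(trimethylsilyl)ethynyl]cyclohex-1-ene-1-carboxylate (racemic) | C[Si](C)(C)C#CC1(O)CCCC=C1C(=O)OC
F7 | step 2 | methyl 6-acetoxy-6-[(trimethylsilyl)ethynyl]cyclohex-1-ene-1-carboxylate (racemic) | C[Si](C)(C)C#CC1(OC(C)=O)CCCC=C1C(=O)OC
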